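**Retrosynthetic overview**
- The target comes from a daucene-4,6,10-triol by angeloylation of C10–OH (the C4/C6 diol masked in the flask as a phenylboronate) and then benzoylation of C6–OH.
- The triol is cut at C6–C7: a cyclopentanecarbaldehyde whose C1 carries a cis-2-isopropenyloxirane closes reductively (SmI2) to the seven-membered ring.
- Enabling feature: the C7=C8 methylidene is bonded directly to the C9–C10 oxirane and sits trans on the five-membered ring to the C6 formyl group, next to the C4 hydroxyl. A ketyl at C6 that reaches C7 leaves a radical at C8 beside the strained three-membered ring, and its opening gives C8=C9 and the C10 alkoxide.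
- The cyclopentane comes from an intramolecular aldol (C4–C5) of a 1,6-keto aldehyde, itself made by ozonolytic C=C cleavage of a cyclohexene. The oxirane comes from γ-chloroallylboration of a Diels–Alder aldehyde that sets C1.
- Ring order: cyclohexene (Diels–Alder), oxirane, cyclohexene cleaved, cyclopentane (aldol), cycloheptene (key step, oxirane opened).

Key step: step 6

Remark on the chemistry: locants C1–C10 in the text are daucane locants (C1 methyl-bearing ring-fusion carbon, C4 isopropyl carbinol carbon, C5 ring-fusion CH, C6 benzoyloxy carbon, C7 ring CH2, C8=C9 ring alkene, C10 acyloxy carbon), and the enoate is read as the (2Z)-2-methylbut-2-enoate (angelate).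

Step 1
Reactants: 1 3-methylbut-1-yne; 2 ethene
Product: 3 2-(propan-2-yl)buta-1,3-diene
Conditions: ethene (4 bar), second-generation Grubbs catalyst RuCl2(=CHPh)(H2IMes)(PCy3) (3 mol%), CH2Cl2, rt; diene distilled and used as a solution
Reagents that add atoms: none
Why: Ethene–alkyne cross (enyne) metathesis of a terminal alkyne gives the 2-substituted 1,3-diene directly, and no stereocentre is formed.

Step 2
Reactants: 3 2-(propan-2-yl)buta-1,3-diene; 4 2-methylprop-2-enal
Product: 5 (1S)-1-methyl-4-(propan-2-yl)cyclohex-3-ene-1-carbaldehyde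
Conditions: (S)-1-(2-methylphenyl)-3,3-diphenyltetrahydro-1H,3H-pyrrolo[1,2-c][1,3,2]oxazaborole (10 mol%), HNTf2 (8 mol%), CH2Cl2, −78 → −40 °C
Reagents that add atoms: none
Why: Catalytic enantioselective Diels–Alder reaction in which the 2-alkyl diene and the acid-activated 2-substituted enal combine with 1,4 ("para") regiochemistry, and the protonated oxazaborolidine shields one face of the bound s-trans enal so that the quaternary centre C1 should form as S (the mirror-image catalyst is taken if the facial sense should turn out opposite).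

Step 3
Reactants: 5 (1S)-1-methyl-4-(propan-2-yl)cyclohex-3-ene-1-carbaldehyde; 6 3-chloro-2-methylprop-1-ene
Product: 8 (2S,3R)-2-[(1S)-1-methyl-4-(propan-2-yl)cyclohex-3-en-1-yl]-3-(prop-1-en-2-yl)oxirane, via syn-chlorohydrin 7 (not isolated)
Conditions: 6, LiN(c-C6H11)2, (+)-B-methoxydiisopinocampheylborane, Et2O, −95 °C; BF3·OEt2; then 5, −95 → −78 °C; then 3 M NaOH, 30% H2O2, 0 °C → rt
Reagents that add atoms: none
Why: γ-Chloroallylboration with the 2-methyl homologue of the known (Z)-γ-chloroallyl-diisopinocampheylborane through a closed chair transition state, in which the Z-chloroalkene geometry should give the syn chlorohydrin, the isopinocampheyl groups (from (−)-α-pinene) should direct addition to the re face of the formyl group and so set C10, and the alkaline work-up closes the oxirane by intramolecular SN2 with inversion at C9 to the cis-oxirane.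

Step 4
Reactants: 8 (2S,3R)-2-[(1S)-1-methyl-4-(propan-2-yl)cyclohex-3-en-1-yl]-3-(prop-1-en-2-yl)oxirane
Product: 9 (3S)-3,7-dimethyl-6-oxo-3-[(2S,3R)-3-(prop-1-en-2-yl)oxiran-2-yl]octanal
Conditions: O3 (1.0 equiv, titrated solution), pyridine, CH2Cl2, −78 °C; then Me2S, −78 °C → rt
Reagents that add atoms: ozone, [O-][O+]=O
Why: Ozonolysis with reductive work-up, in which electrophilic ozone should attack the trisubstituted, alkyl-substituted ring alkene much faster than the 1,1-disubstituted alkene that is deactivated by the adjacent oxirane oxygen, and no stereocentre is touched.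

Step 5
Reactants: 9 (3S)-3,7-dimethyl-6-oxo-3-[(2S,3R)-3-(prop-1-en-2-yl)oxiran-2-yl]octanal
Product: 10 (1R,2R,5S)-2-hydroxy-5-methyl-5-[(2S,3R)-3-(prop-1-en-2-yl)oxiran-2-yl]-2-(propan-2-yl)cyclopentane-1-carbaldehyde
Conditions: pyrrolidine (20 mol%), AcOH (20 mol%), THF, 0 °C → rt
Reagents that add atoms: none
Why: Enamine-mediated intramolecular aldol addition (5-enolexo, exo-trig) of the aldehyde α-carbon C5 to the isopropyl ketone C4, helped by the quaternary C1 in the chain; because the addition is reversible and C5 is epimerisable, thermodynamic control should place the three large groups (oxiranyl chain on C1, formyl on C5, isopropyl on C4) pseudo-equatorial, that is 1,2-trans/1,2-trans, which sets C4 (hydroxyl cis to the formyl group and hydrogen-bonded to it) and C5 relative to C1.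

Step 6
Reactants: 10 (1R,2R,5S)-2-hydroxy-5-methyl-5-[(2S,3R)-3-(prop-1-en-2-yl)oxiran-2-yl]-2-(propan-2-yl)cyclopentane-1-carbaldehyde
Product: 11 (3R,3aS,4S,8R,8aS)-6,8a-dimethyl-3-(propan-2-yl)-1,2,3,3a,4,5,8,8a-octahydroazulene-3,4,8-triol
Conditions: SmI2 (3 equiv), HMPA (12 equiv), THF, −78 → −20 °C, slow addition of 10 (final 5 mM); aq NH4Cl
Reagents that add atoms: none
Why: Proposed new method: SmI2/HMPA reduces the aldehyde to a samarium ketyl that adds 7-endo-trig to the unsubstituted methylidene carbon C7, and the tertiary oxiranylcarbinyl radical so formed at C8 opens the adjacent C9–O bond at once (strain release), the alkoxyl radical being reduced by a second SmI2 to the C10 alkoxide, so that C6–C7, the C8=C9 double bond and the C10 hydroxyl arise together. The closest known reaction types are the SmI2-promoted reductive coupling of ketones with vinyl oxiranes to 2-ene-1,5-diols and SmI2/HMPA endo ketyl–olefin cyclisations to medium rings, and the 7-endo closure of an aldehyde onto a vinyl oxirane is the untested part. The only ring closed is the cycloheptene, by 7-endo-trig radical closure, while the oxirane is opened. The new stereocentre C6 should be controlled by samarium bridging the ketyl oxygen and the C4 oxygen, with C7 bonding anti to C4 so that the C6 oxygen becomes pseudo-equatorial and H6 anti to H5, whereas C10 keeps the configuration of the oxirane and the ring enforces the Z alkene. The step needs 7-endo instead of 6-exo attack and C–O instead of C–C scission of the oxirane: the 1,1-disubstituted alkene offers only its CH2 terminus and gives a tertiary radical, the alkyl-substituted oxirane carbon disfavours C–C scission, and the cis-oxirane lets the ring close without a trans-fused three-membered ring. Should divalent samarium reduce the vinyl oxirane first, the allylsamarium formed should add to the aldehyde through the same CH2 terminus (attack through C9 would need a trans-fused bicyclo[3.3.0]octane), so both pathways converge on 11.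

Step 7
Reactants: 11 (3R,3aS,4S,8R,8aS)-6,8a-dimethyl-3-(propan-2-yl)-1,2,3,3a,4,5,8,8a-octahydroazulene-3,4,8-triol; 12 (2Z)-2-methylbut-2-enoic acid; 13 phenylboronic acid
Product: 16 (3R,3aS,4S,8R,8aS)-3,4-dihydroxy-6,8a-dimethyl-3-(propan-2-yl)-1,2,3,3a,4,5,8,8a-octahydroazulen-8-yl (2Z)-2-methylbut-2-enoate, via triol phenylboronate 14 (not isolated), via angeloylated phenylboronate 15 (not isolated)
Conditions: 13 (1.05 equiv), 4 Å molecular sieves, toluene, rt; then 12, 2,4,6-trichlorobenzoyl chloride, Et3N (premixed in toluene, rt), 75 °C; then pinacol, rt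
Reagents that add atoms: none
Why: The tertiary C4 and secondary C6 hydroxyls are the only 1,3-diol pair and should close a six-membered cyclic phenylboronate that leaves C10–OH alone free for a Yamaguchi-type mixed-anhydride esterification, run without a nucleophilic catalyst so that the Z enoate does not isomerise, after which pinacol transesterification releases the diol.

Step 8
Reactants: 16 (3R,3aS,4S,8R,8aS)-3,4-dihydroxy-6,8a-dimethyl-3-(propan-2-yl)-1,2,3,3a,4,5,8,8a-octahydroazulen-8-yl (2Z)-2-methylbut-2-enoate; 17 benzoyl chloride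
Product: 18 (3R,3aS,4S,8R,8aS)-4-(benzoyloxy)-3-hydroxy-6,8a-dimethyl-3-(propan-2-yl)-1,2,3,3a,4,5,8,8a-octahydroazulen-8-yl (2Z)-2-methylbut-2-enoate
Conditions: 17 (1.5 equiv), pyridine, DMAP (10 mol%), CH2Cl2, 0 °C → rt
Reagents that add atoms: none
Why: Nucleophile-catalysed acylation of the secondary C6 hydroxyl, the tertiary C4 hydroxyl being too hindered to react under these conditions, and no stereocentre is affected.

**Compound list**
1 | 3-methylbut-1-yne | CC(C)C#C | starting material
2 | ethene | C=C | starting material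
3 | 2-(propan-2-yl)buta-1,3-diene | C=CC(=C)C(C)C | intermediate
4 | 2-methylprop-2-enal | CC(=C)C=O | starting material
5 | (1S)-1-methyl-4-(propan-2-yl)cyclohex-3-ene-1-carbaldehyde | O=C[C@]1(C)CC=C(C(C)C)CC1 | intermediate
6 | 3-chloro-2-methylprop-1-ene | CC(=C)CCl | starting material
7 | (1S,2S)-2-chloro-3-methyl-1-[(1S)-1-methyl-4-(propan-2-yl)cyclohex-3-en-1-yl]but-3-en-1-ol (syn-chlorohydrin) | CC(C)C1=CC[C@](C)(CC1)[C@H](O)[C@@H](Cl)C(C)=C | intermediate
8 | (2S,3R)-2-[(1S)-1-methyl-4-(propan-2-yl)cyclohex-3-en-1-yl]-3-(prop-1-en-2-yl)oxirane (cis-oxirane) | CC(C)C1=CC[C@](C)(CC1)[C@@H]2O[C@@H]2C(C)=C | intermediate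
9 | (3S)-3,7-dimethyl-6-oxo-3-[(2S,3R)-3-(prop-1-en-2-yl)oxiran-2-yl]octanal | O=CC[C@](C)(CCC(=O)C(C)C)[C@@H]1O[C@@H]1C(C)=C | intermediate
10 | (1R,2R,5S)-2-hydroxy-5-methyl-5-[(2S,3R)-3-(prop-1-en-2-yl)oxiran-2-yl]-2-(propan-2-yl)cyclopentane-1-carbaldehyde | O=C[C@H]1[C@](O)(C(C)C)CC[C@]1(C)[C@@H]2O[C@@H]2C(C)=C | intermediate
11 | (3R,3aS,4S,8R,8aS)-6,8a-dimethyl-3-(propan-2-yl)-1,2,3,3a,4,5,8,8a-octahydroazulene-3,4,8-triol | O[C@@H]1C=C(C)C[C@H](O)[C@@H]2[C@]1(C)CC[C@@]2(O)C(C)C | intermediate
12 | (2Z)-2-methylbut-2-enoic acid (angelic acid) | C/C=C(/C)C(=O)O | starting material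
13 | phenylboronic acid | OB(O)c1ccccc1 | starting material
14 | cyclic phenylboronate of 11 over the C4 and C6 oxygens (2-phenyl-1,3,2-dioxaborinane ring, C10 hydroxyl free) | O[C@@H]1C=C(C)C[C@H](OB(c3ccccc3)O4)[C@@H]2[C@]1(C)CC[C@@]24C(C)C | intermediate
15 | C10 (2Z)-2-methylbut-2-enoate of phenylboronate 14 | C/C=C(/C)C(=O)O[C@@H]1C=C(C)C[C@H](OB(c3ccccc3)O4)[C@@H]2[C@]1(C)CC[C@@]24C(C)C | intermediate
16 | (3R,3aS,4S,8R,8aS)-3,4-dihydroxy-6,8a-dimethyl-3-(propan-2-yl)-1,2,3,3a,4,5,8,8a-octahydroazulen-8-yl (2Z)-2-methylbut-2-enoate | C/C=C(/C)C(=O)O[C@@H]1C=C(C)C[C@H](O)[C@@H]2[C@]1(C)CC[C@@]2(O)C(C)C | intermediate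
17 | benzoyl chloride | O=C(Cl)c1ccccc1 | starting material
18 | (3R,3aS,4S,8R,8aS)-4-(benzoyloxy)-3-hydroxy-6,8a-dimethyl-3-(propan-2-yl)-1,2,3,3a,4,5,8,8a-octahydroazulen-8-yl (2Z)-2-methylbut-2-enoate | C/C=C(/C)C(=O)O[C@@H]1C=C(C)C[C@H](OC(=O)c2ccccc2)[C@@H]2[C@]1(C)CC[C@@]2(O)C(C)C | target

Total step count: 8. Longest linear sequence: 8 steps (1 to 18).

**Steps most likely to fail**

1. Step 6 (proposed new method). What may go wrong: pinacol dimerisation or plain reduction of the aldehyde; reductive opening of the vinyl oxirane without ring closure; 6-exo closure; poor facial selectivity at C6.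
Fallback, known chemistry only, sets out from 5 and returns at 11; it closes the seven-membered ring by metathesis at C8=C9 instead. Vinylmagnesium bromide (THF, −78 °C) adds to 5 and the C10 epimers are separated to give (1R)-1-[(1S)-1-methyl-4-(propan-2-yl)cyclohex-3-en-1-yl]prop-2-en-1-ol F1. Et3SiCl and imidazole give its triethylsilyl ether F2. Ozonolysis as in step 4 gives (3S)-3,7-dimethyl-6-oxo-3-[(1R)-1-(triethylsilyloxy)prop-2-en-1-yl]octanal F3. The aldol closure of step 5 gives (1R,2R,5S)-2-hydroxy-5-methyl-2-(propan-2-yl)-5-[(1R)-1-(triethylsilyloxy)prop-2-en-1-yl]cyclopentane-1-carbaldehyde F4. Chelation-controlled addition of 2-methylallylmagnesium chloride to the formyl group should give the C6 homoallylic alcohol F5. Ring-closing metathesis with the second-generation Grubbs catalyst should give (3R,3aS,4S,8R,8aS)-6,8a-dimethyl-3-(propan-2-yl)-8-(triethylsilyloxy)-1,2,3,3a,4,5,8,8a-octahydroazulene-3,4-diol F6, and Bu4NF then gives 11.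

2. Step 3. What may go wrong: α-elimination of the lithiated chloride before boron capture; loss of the Z geometry of the methyl-substituted chloroallylborane, which would erode the syn selectivity and hence the cis geometry of the oxirane; incomplete facial control at C10.
Fallback sets out from 5 and returns at 8. The Bu2BOTf/i-Pr2NEt syn-aldol (Evans aldol) of (4R)-4-benzyl-3-(chloroacetyl)-1,3-oxazolidin-2-one with 5 should give the (2R,3S)-2-chloro-3-hydroxy imide F7. Me(MeO)NH·HCl with AlMe3 gives the N-methoxy-N-methylamide F8. K2CO3 in MeOH closes the cis-oxirane amide F9. MeMgBr gives the cis-epoxy methyl ketone F10, and Wittig methylenation (Ph3P=CH2) gives 8.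

3. Step 5. What may go wrong: an unfavourable aldol equilibrium at the hindered isopropyl ketone; dehydration to the enal; attack of the amine on the vinyl oxirane; poor facial selectivity at C4 if retro-aldol equilibration is slow.
Fallback sets out from 9 and returns at 10. Piperidinium acetate in hot benzene drives the dehydrative aldol condensation to (5S)-5-methyl-5-[(2S,3R)-3-(prop-1-en-2-yl)oxiran-2-yl]-2-(propan-2-yl)cyclopent-1-ene-1-carbaldehyde F11. Weitz–Scheffer epoxidation (H2O2, NaOH, MeOH, 0 °C) from the face anti to the oxiranyl side chain should give (1R,2R,5R)-2-methyl-2-[(2S,3R)-3-(prop-1-en-2-yl)oxiran-2-yl]-5-(propan-2-yl)-6-oxabicyclo[3.1.0]hexane-1-carbaldehyde F12. Reductive opening of the carbonyl-activated oxirane at its α-carbon with Na[PhSeB(OEt)3] (from (PhSe)2 and NaBH4, EtOH, AcOH) should give 10.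

**Further compounds**
F1 | step 6 | (1R)-1-[(1S)-1-methyl-4-(propan-2-yl)cyclohex-3-en-1-yl]prop-2-en-1-ol | CC(C)C1=CC[C@](C)(CC1)[C@H](O)C=C
F2 | step 6 | triethyl{[(1R)-1-[(1S)-1-methyl-4-(propan-2-yl)cyclohex-3-en-1-yl]prop-2-en-1-yl]oxy}silane | CC(C)C1=CC[C@](C)(CC1)[C@H](O[Si](CC)(CC)CC)C=C
F3 | step 6 | (3S)-3,7-dimethyl-6-oxo-3-[(1R)-1-(triethylsilyloxy)prop-2-en-1-yl]octanal | O=CC[C@](C)(CCC(=O)C(C)C)[C@H](O[Si](CC)(CC)CC)C=C
F4 | step 6 | (1R,2R,5S)-2-hydroxy-5-methyl-2-(propan-2-yl)-5-[(1R)-1-(triethylsilyloxy)prop-2-en-1-yl]cyclopentane-1-carbaldehyde | O=C[C@H]1[C@](O)(C(C)C)CC[C@]1(C)[C@H](O[Si](CC)(CC)CC)C=C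
F5 | step 6 | (1S)-1-[(1S,2R,5S)-2-hydroxy-5-methyl-2-(propan-2-yl)-5-[(1R)-1-(triethylsilyloxy)prop-2-en-1-yl]cyclopentyl]-3-methylbut-3-en-1-ol | C=C(C)C[C@H](O)[C@H]1[C@](O)(C(C)C)CC[C@]1(C)[C@H](O[Si](CC)(CC)CC)C=C
F6 | step 6 | (3R,3aS,4S,8R,8aS)-6,8a-dimethyl-3-(propan-2-yl)-8-(triethylsilyloxy)-1,2,3,3a,4,5,8,8a-octahydroazulene-3,4-diol | CC[Si](CC)(CC)O[C@@H]1C=C(C)C[C@H](O)[C@@H]2[C@]1(C)CC[C@@]2(O)C(C)C
F7 | step 3 | (4R)-4-benzyl-3-{(2R,3S)-2-chloro-3-hydroxy-3-[(1S)-1-methyl-4-(propan-2-yl)cyclohex-3-en-1-yl]propanoyl}-1,3-oxazolidin-2-one | CC(C)C1=CC[C@](C)(CC1)[C@H](O)[C@@H](Cl)C(=O)N2C(=O)OC[C@H]2Cc3ccccc3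
F8 | step 3 | (2R,3S)-2-chloro-3-hydroxy-N-methoxy-N-methyl-3-[(1S)-1-methyl-4-(propan-2-yl)cyclohex-3-en-1-yl]propanamide | CC(C)C1=CC[C@](C)(CC1)[C@H](O)[C@@H](Cl)C(=O)N(C)OC
F9 | step 3 | (2S,3S)-N-methoxy-N-methyl-3-[(1S)-1-methyl-4-(propan-2-yl)cyclohex-3-en-1-yl]oxirane-2-carboxamide (cis) | CC(C)C1=CC[C@](C)(CC1)[C@@H]2O[C@@H]2C(=O)N(C)OC
F10 | step 3 | 1-{(2S,3S)-3-[(1S)-1-methyl-4-(propan-2-yl)cyclohex-3-en-1-yl]oxiran-2-yl}ethan-1-one (cis) | CC(C)C1=CC[C@](C)(CC1)[C@@H]2O[C@@H]2C(C)=O
F11 | step 5 | (5S)-5-methyl-5-[(2S,3R)-3-(prop-1-en-2-yl)oxiran-2-yl]-2-(propan-2-yl)cyclopent-1-ene-1-carbaldehyde | O=CC1=C(C(C)C)CC[C@]1(C)[C@@H]2O[C@@H]2C(C)=C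
F12 | step 5 | (1R,2R,5R)-2-methyl-2-[(2S,3R)-3-(prop-1-en-2-yl)oxiran-2-yl]-5-(propan-2-yl)-6-oxabicyclo[3.1.0]hexane-1-carbaldehyde | O=C[C@@]12O[C@@]2(C(C)C)CC[C@]1(C)[C@@H]3O[C@@H]3C(C)=C
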